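# Total synthesis plan for CNP0208239.1 (compound 40) by ring contraction of a fourteen-membered furan lactone

## The problem

Compound 40 is a briarane-type diterpenoid in which a cyclohexene (ring A: C1, C10, C11, C12, C13, C14, with C11=C12) is trans-fused through the C1–C10 bond to a ten-membered carbocycle (C1–C10); the larger ring also carries an α-methyl-γ-ylidene butenolide at C7–C8 (C17, C19 and the lactone oxygen), and the methyl groups are C15 on C1, C16 on C5, C18 on C17 and C20 on C11. Five stereocentres, all S, have to be set: the quaternary C1, C2 (isovalerate), C5 (tertiary alcohol), C10 and C14 (acetate, trans to C15 on ring A). C1 and C10 are vicinal and define the ring fusion (C15 and H-10 anti), and C2 stands next to C1 and can direct both. C14 is a neopentyl carbinol better left to a reagent, and C5 is cut off from the other centres by two methylene groups on one side and the planar butenolide on the other, so it has to come from the chiral pool. The C6=C7 alkene is (E) by the sequence rule but cis inside the ten-membered ring, so the ring can be left to impose it. The weak points are the enol lactone (base, hydride, nucleophiles), the C5 carbinol, which becomes allylic to it and prone to ionise, and two different esters on hindered, 1,3-related secondary oxygens (C14 and C2) that can exchange acyl groups; the butenolide should therefore travel as a furan and the acyl groups should arrive late. The decisive feature is the pair C1/C10: with a carboxyl at C14 and an alkene at C11=C12, the unit C14–C1–C10–C11=C12 is a γ,δ-unsaturated acid, the retron of an ester enolate Claisen rearrangement. Because C1 and C10 are both ring atoms, the allyl ester can be a fourteen-membered lactone (carbonyl C14, oxygen on C12) that contracts to the ten-membered ring as C1–C10 forms, so the ring least willing to close end to end never has to.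

## Retrosynthesis

**Ester and silyl groups (40 ⇒ 39 ⇒ 38).** The C2–O acyl bond is cut first, then the two O–Si bonds. The isovalerate comes last because it has α-hydrogens that would not survive the enolisation or the hydride steps, and because late acylation shortens the time a free C2 hydroxyl spends beside the C14 acetate. Diol 39 and bis(triethylsilyl) ether 38 differ from 40 only in these groups. The forward steps need a fluoride source mild enough for the enol lactone and an acylation that takes the secondary C2 hydroxyl and leaves the tertiary C5 hydroxyl.

**Ylidene butenolide (38 ⇒ 36 ⇒ 34).** The C6=C7 alkene is returned to the C7 hemiketal of hydroxybutenolide 36, and the C7–O and C19=O bonds of 36 to the two α-carbons of furan 34. The 2,3,4-trisubstituted furan has a single α-hydrogen (on C19), so singlet oxygen and base can give only one hydroxybutenolide; the hemiketal has hydrogens only on C6, so dehydration can place the alkene only where it is wanted. Building the lactone onto a C7 ketone was set aside because that ketone would sit β to the C5 carbinol (retro-aldol). Furan 34 tolerates bases, hydrides and organometallic reagents that 38 would not. The forward steps must spare the C11=C12 alkene (ene reaction) and the C5 silyl ether (ionisation).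

**Ring A (34 ⇒ 33 ⇒ 32 ⇒ 31 ⇒ 30 ⇒ 29).** The C11=C12 alkene is opened by retro-metathesis to an isopropenyl group on C10 and an allyl group on C14 (33). The acetate is removed (32), and C13–C14 is cut by retro-allylation to aldehyde 31, which is acid 29 after two redox steps (30). These cuts are preferred to an aldol or alkylative closure of ring A because they leave on the ten-membered ring exactly what a Claisen rearrangement delivers: a carboxyl carbon on C1 and an isopropenyl group on C10. Acid 29 has one ring and one stereocentre fewer than 34. The forward sequence needs reagent control at C14 on a neopentyl aldehyde and a metathesis that forms a trisubstituted alkene between two substituted carbons.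

**Ring contraction (29 ⇒ 26), the key disconnection.** The C1–C10 bond is cut and C12 is reconnected to the carboxyl oxygen, so acid 29 becomes fourteen-membered lactone 26 by way of silyl ketene acetal 27. This is preferred to cutting C5–C6, C6–C7 or C8–C9 (all direct ten-membered closures) for three reasons:
- the ring that must be closed end to end is a fourteen-membered lactone;
- the two adjacent stereocentres, the quaternary one included, form together in one chair transition state;
- their absolute sense can be taken from the C2 stereocentre that an aldol supplies.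

Lactone 26 has no quaternary carbon and only two stereocentres that matter, C2 and C5, since C1 is erased on enolisation. The forward reaction needs the (E)-alkene, the ketene acetal with C2 anti to the ring oxygen, a chair, and addition of C10 to the face of C1 on which the C3 chain lies. That last requirement decided the C2 protecting group. A free C2 hydroxyl would fix the enolate geometry by chelation, but it would hold the C2 oxygen in the enolate plane and turn C3, and with it the tether to C10, to the other face of C1. A bulky, non-chelating silyl ether leaves allylic strain in charge (H-2 in the plane) and gives the sense required.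

**Lactone (26 ⇒ 24).** The C14–O bond is cut to seco acid 24, which has a primary allylic alcohol at C12. Lactonisation is chosen over closing the large ring at a C–C bond because fourteen-membered lactones form readily from activated esters and epimerisation at C1 would not matter. The forward step needs only high dilution.

**Propionate unit (24 ⇒ 23 ⇒ 21 ⇒ 20 ⇒ 17 + 18).** The C12 alcohol is taken back to the methyl ester (23), the acid to the acyl oxazolidinone (21, 20), and the C1–C2 bond is cut by a retro-aldol to aldehyde 17 and propionyl oxazolidinone 18. The auxiliary-controlled syn aldol sets C2, the one new stereocentre that survives, and brings C1, C14 and C15 in one step. The C12 ester is kept until after the aldol because it deactivates the C10=C11 alkene in the oxidative cleavage that makes 17. The forward sequence needs a reduction of the ester that leaves the carboxyl group alone.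

**Side chain and aldehyde (17 ⇒ 15 ⇒ 10 + 12).** The C2 aldehyde is traced to the terminal alkene of 15, and the C8–C9 bond is cut to furyl bromide 10 and allylic bromide 12. C8–C9 is preferred to C9–C10 because it uses the bromine that has already directed the first lithiation and a four-carbon electrophile of fixed (E) geometry made in one step from methyl tiglate 11. The forward coupling must join at the CH2 terminus of the allyl unit and keep the alkene geometry.

**Furan core and C5 (10 ⇒ 9 ⇒ 8 ⇒ 3 + 5; 3 ⇒ 1; 5 ⇒ 4).** The silyl ether is removed (9), then C3–C4 (allyl anion on epoxide 8) and C6–C7 (furyllithium on the epoxide of tosylate 5) are cut in turn. The 2-methylglycidol skeleton thus serves as a double electrophile: its epoxide carbon becomes C6 and its carbinol carbon C4, so the C5 configuration passes unchanged from (S)-2-methylglycidol 4. Bromofuran 3 comes from 3,4-dibromofuran 1 by one bromine–lithium exchange and methylation. The remaining bromine acidifies the neighbouring α-hydrogen, which makes the lithiation regioselective, and later becomes the C8 handle.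

## Roads not taken

**Alternative 1: ring A first, by asymmetric conjugate addition with aldol trapping.**
- Cut: C9–C10 and C1–C2, both on a ring A cyclohexenone.
- Forward key step: a copper catalyst carrying a chiral phosphine adds silylmethyl Grignard reagent A4 to C10 of enone A2, and the C1 enolate is trapped with aldehyde A3. This gives aldol A1 with C10, C1 and C2 set in one flask.
- Merits: three contiguous stereocentres, the quaternary one included, come from achiral materials and a catalytic amount of chiral ligand. Ring A is complete from the outset, with C14 and C11 as differentiated carbonyl groups. A1 is reached in a handful of steps, where the chosen plan needs fourteen to hold the same triad in 29.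
- Weak points: C10 of A2 is flanked by the ketal carbon and the enone is α-substituted, the pattern on which such additions are slowest and least selective. The fully substituted enolate must then form a quaternary carbon in a reversible aldol with an enolisable aldehyde, and the C2 configuration is not assured. Above all, A1 leaves the whole ten-membered ring open: C5 is still a masked ketone that must be made stereogenic far from any control element, and C6–C9 with the lactone must still be attached and closed end to end.
- Comparison: up to A1 this road is better in speed and in the catalytic origin of its chirality, and it needs no allylation–metathesis sequence for ring A. The chosen plan sets against this an easy ring closure (fourteen-membered lactonisation) followed by an intramolecular pericyclic contraction, and a C5 centre bought from 4. Its risk lies in one well-understood step and not in an unsolved macrocyclisation at the end.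

**Alternative 2: nitrile oxide cycloaddition that closes the ten-membered ring.**
- Cut: C6–C7 and O–C5 (retro-1,3-dipolar cycloaddition).
- Forward key step: nitrile oxide A6, generated on C7 of the (Z)-enoate arm, adds across the 1,1-disubstituted C5=C6 alkene to give isoxazoline-bridged carbocycle A5.
- Merits: one step closes the ring, forms C6–C7 and puts oxygen on C5 with the normal regiochemistry. Both acyl groups and all ring A stereocentres are already in place. After N–O cleavage the C7 carbonyl would lactonise with the ester and dehydrate to 40, so the endgame is about four steps against nine after the key step of the chosen plan, with no furan photooxygenation.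
- Weak points: end-to-end closure of a ten-membered ring by cycloaddition is disfavoured by entropy and transannular strain, and dimerisation of the nitrile oxide competes at any practical concentration. The dipole is hindered and conjugated to a tetrasubstituted alkene. The quaternary C5 centre would be created with only remote centres (C1, C2, C10) to direct it across a forming medium ring. The tetrasubstituted (Z)-enoate must be made geometrically pure, and the esters must survive the reductive N–O cleavage.
- Comparison: if the cycloaddition worked with useful facial selectivity, this road would be shorter than the chosen one and better in protecting-group economy. The chosen plan sets against it a C5 centre of certain configuration and a ten-membered ring formed inside a pre-organised fourteen-membered ring, at the price of carrying silyl groups and a furan to a late stage.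

**Alternative 3: carbonyl-ene annulation of ring A.**
- Cut: C13–C14 (retro-ene), opening ring A on a finished ten-membered ring.
- Forward key step: in aldehyde A8 the terminal C13 of the butenyl group on C10 attacks the C14 aldehyde while H-11 passes to oxygen. This gives alcohol A7 with C13–C14, the C11=C12 alkene and the C14 carbinol formed together.
- Merits: ring A, its trisubstituted alkene and the C14 hydroxyl arise in one atom-economical step with no carbon lost, where the chosen plan spends five steps between 29 and 34. A7 needs only acetylation and desilylation. A8 could in principle come from the same kind of ring contraction with a different allylic unit, so this road is compatible with the chosen key step.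
- Weak points: the ene hydrogen and the carbonyl are both held on the ring being formed, so the concerted transition state is bridged and strained. A stepwise cationic pathway under a Lewis acid is more likely, with loss of control over the alkene position. The C14 configuration depends on the aldehyde rotamer and has no evident bias towards the alcohol trans to C15. The Lewis acid would meet the enol lactone and the ionisable allylic C5 silyl ether of A8. C11 has to be made as a stereocentre only to be destroyed, and the step does nothing for the ten-membered ring, which is the real problem.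
- Comparison: in step economy for ring A this road is better. The chosen plan sets against it reagent control at C14, a metathesis of well-understood scope, and construction of ring A while the lactone is still a robust furan.

Key step: step 14

## Route

Assumption: the allylborane made from (+)-α-pinene is taken to add to the Si face of α-quaternary aldehyde 31 as it does with pivalaldehyde, and the locants C1–C20 defined above are kept for every intermediate.

Step 1
Reactants: 1 3,4-dibromofuran
Product: 3 3-bromo-4-methylfuran, via 3-bromo-4-lithiofuran 2 (not isolated)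
Conditions: n-BuLi (1.0 equiv), Et2O, −78 °C; MeI, −78 → 0 °C
Reagents that add atoms: iodomethane CI
Why: Bromine–lithium exchange at one of the two equivalent C–Br bonds gives a 3-furyllithium that is stable at −78 °C and is methylated by MeI (halogen–metal exchange and alkylation); the remaining bromine later directs lithiation and serves as the C8 handle.

Step 2
Reactants: 4 (S)-2-methylglycidol
Product: 5 (R)-(2-methyloxiran-2-yl)methyl 4-methylbenzenesulfonate
Conditions: TsCl, Et3N, DMAP (cat.), CH2Cl2, 0 °C
Reagents that add atoms: 4-methylbenzenesulfonyl chloride Cc1ccc(cc1)S(Cl)(=O)=O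
Why: O-Sulfonylation of the primary alcohol leaves the quaternary stereocentre untouched; the descriptor changes from S to R only because the sequence-rule ranking changes.

Step 3
Reactants: 3 3-bromo-4-methylfuran; 5 (R)-(2-methyloxiran-2-yl)methyl 4-methylbenzenesulfonate
Product: 8 (R)-2-[(3-bromo-4-methylfuran-2-yl)methyl]-2-methyloxirane, via 3-bromo-2-lithio-4-methylfuran 6 (not isolated), via hydroxy tosylate 7 (not isolated)
Conditions: LiN(i-Pr)2, THF, −78 °C; 5, BF3·OEt2, −78 °C; then K2CO3, MeOH, 0 °C → rt
Reagents that add atoms: none
Why: The amide base removes the furan α-hydrogen flanked by oxygen and bromine (directed lithiation), and the BF3-activated epoxide is opened at its unsubstituted carbon to form C6–C7, while the neopentyl tosylate is not displaced at −78 °C. Base then closes the tertiary alkoxide onto the tosylate (intramolecular Williamson reaction, 3-exo-tet), moving the epoxide to C4–C5 without touching the C5 stereocentre.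

Step 4
Reactants: 8 (R)-2-[(3-bromo-4-methylfuran-2-yl)methyl]-2-methyloxirane
Product: 9 (S)-1-(3-bromo-4-methylfuran-2-yl)-2-methylhex-5-en-2-ol
Conditions: CH2=CHCH2MgBr, CuI (10 mol %), THF, −40 → 0 °C
Reagents that add atoms: allylmagnesium bromide C=CC[Mg]Br
Why: Copper-catalysed Grignard opening of the 2,2-disubstituted epoxide at its CH2 terminus forms C3–C4; the catalyst outruns Lewis-acid rearrangement of the epoxide, and the furyl bromide is inert to the reagent at this temperature.

Step 5
Reactants: 9 (S)-1-(3-bromo-4-methylfuran-2-yl)-2-methylhex-5-en-2-ol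
Product: 10 (S)-triethyl{[1-(3-bromo-4-methylfuran-2-yl)-2-methylhex-5-en-2-yl]oxy}silane
Conditions: Et3SiOTf, 2,6-lutidine, CH2Cl2, −78 → 0 °C
Reagents that add atoms: triethylsilyl trifluoromethanesulfonate CC[Si](CC)(CC)OS(=O)(=O)C(F)(F)F
Why: Silylation of the tertiary alcohol with the silyl triflate; the ether must mask the C5 hydroxyl through the lithiations, the enolisation and the hydride steps.

Step 6
Reactants: 11 methyl tiglate
Product: 12 methyl (E)-4-bromo-2-methylbut-2-enoate
Conditions: NBS, azobisisobutyronitrile (cat.), PhCF3, 85 °C; distillation
Reagents that add atoms: N-bromosuccinimide O=C1CCC(=O)N1Br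
Why: Wohl–Ziegler allylic bromination at the γ-methyl of the (E)-enoate; the allyl radical keeps the alkene geometry, and the γ-bromide should be separable from the minor bromomethyl isomer by distillation.

Step 7
Reactants: 10 (S)-triethyl{[1-(3-bromo-4-methylfuran-2-yl)-2-methylhex-5-en-2-yl]oxy}silane; 12 methyl (E)-4-bromo-2-methylbut-2-enoate
Product: 15 methyl (E)-2-methyl-4-{4-methyl-2-[(S)-2-methyl-2-(triethylsilyloxy)hex-5-enyl]furan-3-yl}but-2-enoate, via furan-3-yllithium 13 (not isolated), via furan-3-ylzinc chloride 14 (not isolated)
Conditions: n-BuLi, THF, −78 °C; ZnCl2, −78 → 0 °C; 12, Pd(PPh3)4 (5 mol %), 0 °C → rt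
Reagents that add atoms: none
Why: Bromine–lithium exchange, transmetalation to zinc and Negishi coupling with the allylic bromide form C8–C9; the organozinc tolerates the ester, and coupling occurs at the unsubstituted allyl terminus. The (E) geometry is kept because syn/anti exchange would need palladium on the fully substituted carbon.

Step 8
Reactants: 15 methyl (E)-2-methyl-4-{4-methyl-2-[(S)-2-methyl-2-(triethylsilyloxy)hex-5-enyl]furan-3-yl}but-2-enoate
Product: 17 methyl (E)-2-methyl-4-{4-methyl-2-[(S)-2-methyl-5-oxo-2-(triethylsilyloxy)pentyl]furan-3-yl}but-2-enoate, via terminal 1,2-diol 16 (not isolated)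
Conditions: OsO4 (2 mol %), NaIO4, 2,6-lutidine, dioxane/H2O (3:1), rt
Reagents that add atoms: sodium periodate [Na+].[O-]I(=O)(=O)=O; osmium tetroxide O=[Os](=O)(=O)=O
Why: Lemieux–Johnson cleavage: OsO4 dihydroxylates the unhindered monosubstituted alkene much faster than the ester-deactivated trisubstituted alkene or the furan, and NaIO4 cleaves the diol to the C2 aldehyde.

Step 9
Reactants: 17 methyl (E)-2-methyl-4-{4-methyl-2-[(S)-2-methyl-5-oxo-2-(triethylsilyloxy)pentyl]furan-3-yl}but-2-enoate; 18 (R)-4-benzyl-3-propanoyl-1,3-oxazolidin-2-one
Product: 20 syn-aldol imide (C1 R with methyl, C2 S with hydroxyl, C5 S; C14 is the imide carbonyl, C12 the methyl ester), via dibutylboron (Z)-enolate 19 (not isolated)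
Conditions: 18, n-Bu2BOTf, i-Pr2NEt, CH2Cl2, 0 °C; 17, −78 → 0 °C; pH 7 buffer, MeOH, H2O2
Reagents that add atoms: none
Why: Evans syn aldol: the (Z)-boron enolate reacts through a closed chair transition state on the face away from the benzyl group, which with the (R)-auxiliary sets C2 as S (the permanent stereocentre) and C1 as R (erased in step 14) and forms C1–C2.

Step 10
Reactants: 20 syn-aldol imide
Product: 21 C2 triethylsilyl ether of imide 20
Conditions: Et3SiOTf, 2,6-lutidine, CH2Cl2, −78 → 0 °C
Reagents that add atoms: triethylsilyl trifluoromethanesulfonate CC[Si](CC)(CC)OS(=O)(=O)C(F)(F)F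
Why: Silylation of the aldol hydroxyl under non-basic conditions avoids retro-aldol; the bulky non-chelating silyl ether at C2 is the control element needed in step 14.

Step 11
Reactants: 21 C2 triethylsilyl ether of imide 20
Product: 23 C14 carboxylic acid with the C12 methyl ester (C1 R, C2 S, C5 S), via peroxy acid 22 (not isolated)
Conditions: LiOH, H2O2, THF/H2O (3:1), 0 °C; Na2SO3; dil. HCl to pH 4
Reagents that add atoms: hydrogen peroxide OO
Why: Hydroperoxide attacks the exocyclic imide carbonyl selectively (LiOOH cleavage of an N-acyl oxazolidinone) and sulfite reduces the peracid; the hindered conjugated methyl ester should be hydrolysed much more slowly at 0 °C.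

Step 12
Reactants: 23 C14 carboxylic acid with the C12 methyl ester
Product: 24 seco acid (C14 carboxylic acid, C12 primary (E)-allylic alcohol; C1 R, C2 S, C5 S)
Conditions: i-Bu2AlH (3.5 equiv), CH2Cl2, −78 °C; aq. potassium sodium tartrate
Reagents that add atoms: none
Why: The acid is deprotonated by the first equivalent of hydride and as the carboxylate resists reduction at −78 °C, while the enoate is reduced 1,2 to the allylic alcohol with the alkene geometry unchanged (chemoselective ester reduction).

Step 13
Reactants: 24 seco acid
Product: 26 fourteen-membered furan lactone (ring atoms C14, O, C12, C11, C10, C9, C8, C7, C6, C5, C4, C3, C2, C1; 10E; C1 R, C2 S, C5 S; triethylsilyl ethers on C2 and C5), via mixed 2,4,6-trichlorobenzoic anhydride 25 (not isolated)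
Conditions: 2,4,6-Cl3C6H2COCl, Et3N, THF, rt; slow addition to DMAP, toluene, 80 °C (about 1 mM)
Reagents that add atoms: none
Why: Yamaguchi macrolactonisation: DMAP acylates on the mixed anhydride and the primary allylic alcohol closes the unstrained fourteen-membered ring under high dilution; any epimerisation at C1 is of no consequence because C1 becomes trigonal in the next step.

Step 14
Reactants: 26 fourteen-membered furan lactone
Product: 29 ten-membered furanocarbocyclic acid (1S,2S,5S,10S; C1 bears the C14 carboxyl and the C15 methyl, C10 an isopropenyl group, C2 and C5 triethylsilyl ethers), via silyl ketene acetal 27 (not isolated), via trimethylsilyl ester 28 (not isolated)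
Conditions: LiN(i-Pr)2, THF/DMPU (4:1), −78 °C; Me3SiCl/Et3N, −78 °C → rt; toluene, 100 °C; dil. aq. citric acid
Reagents that add atoms: none
Why: Deprotonation at C1 and O-silylation give silyl ketene acetal 27, which undergoes the (3,3) sigmatropic shift of an Ireland–Claisen rearrangement through the six-atom array C1–C14–O–C12–C11–C10, C1–C10 forming as C12–O breaks; the closest known reaction type is the four-atom ring contraction of macrocyclic allylic lactones to 2-alkenylcycloalkanecarboxylic acids. The ten-membered ring is closed by ring contraction, a transannular six-centre bond formation inside the fourteen-membered ring that expels C14 and C11 as the carboxyl and isopropenyl substituents, not by an end-to-end cyclisation. C10 is controlled by the (E)-alkene, which puts C9 pseudo-equatorial in the chair. C1 is controlled by the ketene acetal geometry: the s-cis lactone runs antiperiplanar through C2–C1–C14–O, so enolisation in the dissociating THF/DMPU medium, which also places the larger α-branch syn to the enolate oxygen, should give the ring-trans (Z) ketene acetal from either C1 epimer, with C2 pseudo-equatorial; diequatorial C2/C9 leaves C15 and H-10 anti, the trans fusion of 40. The absolute sense is relayed from C2: allylic 1,3-strain holds H-2 in the ketene acetal plane facing the silyloxy group on C14, the C3 chain then lies on one face and brings C10 to that face, anti to the C2 silyloxy group. The selectivities needed are chair over boat and this facial choice; the eight-atom tether between two pseudo-equatorial positions (as in the Cope rearrangement of (E,E)-cyclodeca-1,5-dienes) and the bulky non-chelating silyl ether are there to secure them. Silylation at −78 °C forestalls β-elimination of the C2 silyloxy group, the furan and both silyl ethers are inert to the amide base, and aqueous work-up hydrolyses silyl ester 28 to 29.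

Step 15
Reactants: 29 ten-membered furanocarbocyclic acid
Product: 30 C14 primary alcohol (1R,2S,5S,10S; descriptor at C1 changes by ranking only)
Conditions: LiAlH4, THF, 0 → 40 °C
Reagents that add atoms: none
Why: LiAlH4 reduces the hindered α-quaternary carboxylic acid to the neopentyl alcohol; silyl ethers, furan and the isolated alkene are inert.

Step 16
Reactants: 30 C14 primary alcohol
Product: 31 C14 aldehyde (1S,2S,5S,10S)
Conditions: Dess–Martin periodinane, NaHCO3, CH2Cl2, 0 °C → rt
Reagents that add atoms: none
Why: Buffered Dess–Martin oxidation gives the non-enolisable α-quaternary aldehyde without touching the furan or the silyl ethers.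

Step 17
Reactants: 31 C14 aldehyde
Product: 32 homoallylic alcohol (14S; C14 bears OH and the allyl group C13–C12; 1R,2S,5S,10S)
Conditions: (−)-Ipc2B(allyl) [from (+)-α-pinene], Et2O, −78 °C → rt; NaBO3·4H2O, THF/H2O
Reagents that add atoms: B-allyldiisopinocampheylborane from (+)-α-pinene C=CCB([C@H]1[C@H](C)[C@H]2C[C@@H](C1)C2(C)C)[C@H]1[C@H](C)[C@H]2C[C@@H](C1)C2(C)C
Why: Brown allylation forms C13–C14 through a closed six-membered transition state that tolerates α-quaternary aldehydes; the isopinocampheyl groups direct allyl to the Si face, which gives 14S under reagent control.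

Step 18
Reactants: 32 homoallylic alcohol
Product: 33 C14 acetate of 32
Conditions: Ac2O, DMAP, pyridine, CH2Cl2, rt
Reagents that add atoms: acetic anhydride CC(=O)OC(C)=O
Why: DMAP-catalysed acetylation of the hindered secondary alcohol; placing the acetate now, while C2 is silylated, differentiates the two secondary oxygens.

Step 19
Reactants: 33 C14 acetate
Product: 34 tricyclic furan (ring A closed, C11=C12; 14-acetate; C2 and C5 triethylsilyl ethers; 1R,2S,5S,10S,14S)
Conditions: second-generation Grubbs catalyst RuCl2(=CHPh)(H2IMes)(PCy3) (5 mol %), CH2Cl2, 40 °C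
Reagents that add atoms: none
Why: Ring-closing metathesis between the monosubstituted alkene and the isopropenyl group closes the six-membered ring A with the trisubstituted C11=C12 alkene and releases ethene (the original C12 leaves with it); the furan does not take part.

Step 20
Reactants: 34 tricyclic furan
Product: 36 γ-hydroxybutenolide (C19 carbonyl, C7 hemiketal, C7 epimers), via furan endoperoxide 35 (not isolated)
Conditions: O2, hν (visible), tetraphenylporphyrin (cat.), i-Pr2NEt, CH2Cl2, −78 °C → rt
Reagents that add atoms: oxygen O=O
Why: Singlet oxygen adds (4+2) across the furan α-carbons far faster than it undergoes the Schenck ene reaction with the trisubstituted alkene, and the amine removes the only bridgehead hydrogen (on C19), so Kornblum–DeLaMare fragmentation can give only the C19 carbonyl and the C7 hemiketal. The C7 epimers converge in the next step.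

Step 21
Reactants: 36 γ-hydroxybutenolide
Product: 38 bis(triethylsilyl) ether of the ylidene butenolide (C6=C7 E; 1R,2S,5S,10S,14S), via C7 methanesulfonate 37 (not isolated)
Conditions: MsCl, Et3N, CH2Cl2, −20 → 0 °C
Reagents that add atoms: none
Why: Sulfonylation of the hemiketal hydroxyl and loss of methanesulfonate with the amine give the enol lactone (dehydration of a γ-hydroxybutenolide to a γ-ylidene butenolide); only C6 carries hydrogen next to C7, and the ten-membered ring should favour the alkene with C5 and C8 cis, which is the (E) isomer of 40.

Step 22
Reactants: 38 bis(triethylsilyl) ether of the ylidene butenolide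
Product: 39 C2,C5-diol (14-acetate; 1S,2S,5S,10S,14S)
Conditions: HF·pyridine, pyridine, THF, 0 °C → rt
Reagents that add atoms: none
Why: Fluoride-mediated cleavage of both triethylsilyl ethers under buffered, weakly acidic conditions should leave the esters and the enol lactone intact and should not promote acetyl migration from O14 to O2.

Step 23
Reactants: 39 C2,C5-diol
Product: 40 CNP0208239.1 (target; 1S,2S,5S,10S,14S, C6=C7 E)
Conditions: (Me2CHCH2CO)2O, DMAP, Et3N, CH2Cl2, 0 °C → rt
Reagents that add atoms: 3-methylbutanoic anhydride CC(C)CC(=O)OC(=O)CC(C)C
Why: DMAP-catalysed acylation takes the secondary C2 hydroxyl; the tertiary C5 hydroxyl is acylated much more slowly, so the diol is differentiated without protection.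

## Compound list

1 | 3,4-dibromofuran | Brc1cocc1Br | starting material
2 | 3-bromo-4-lithiofuran | [Li]c1cocc1Br | intermediate
3 | 3-bromo-4-methylfuran | Cc1cocc1Br | intermediate
4 | (S)-2-methylglycidol | OC[C@@]1(C)CO1 | starting material
5 | (R)-(2-methyloxiran-2-yl)methyl 4-methylbenzenesulfonate | Cc1ccc(cc1)S(=O)(=O)OC[C@@]1(C)CO1 | intermediate
6 | 3-bromo-2-lithio-4-methylfuran | [Li]c1occ(C)c1Br | intermediate
7 | (R)-3-(3-bromo-4-methylfuran-2-yl)-2-hydroxy-2-methylpropyl 4-methylbenzenesulfonate | Cc1coc(C[C@@](C)(O)COS(=O)(=O)c2ccc(C)cc2)c1Br | intermediate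
8 | (R)-2-[(3-bromo-4-methylfuran-2-yl)methyl]-2-methyloxirane | Cc1coc(C[C@]2(C)CO2)c1Br | intermediate
9 | (S)-1-(3-bromo-4-methylfuran-2-yl)-2-methylhex-5-en-2-ol | Cc1coc(C[C@@](C)(O)CCC=C)c1Br | intermediate
10 | (S)-triethyl{[1-(3-bromo-4-methylfuran-2-yl)-2-methylhex-5-en-2-yl]oxy}silane | Cc1coc(C[C@@](C)(O[Si](CC)(CC)CC)CCC=C)c1Br | intermediate
11 | methyl tiglate, methyl (E)-2-methylbut-2-enoate | C/C=C(\C)C(=O)OC | starting material
12 | methyl (E)-4-bromo-2-methylbut-2-enoate | BrC/C=C(\C)C(=O)OC | intermediate
13 | {4-methyl-2-[(S)-2-methyl-2-(triethylsilyloxy)hex-5-enyl]furan-3-yl}lithium | [Li]c1c(C)coc1C[C@@](C)(O[Si](CC)(CC)CC)CCC=C | intermediate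
14 | {4-methyl-2-[(S)-2-methyl-2-(triethylsilyloxy)hex-5-enyl]furan-3-yl}zinc chloride | Cl[Zn]c1c(C)coc1C[C@@](C)(O[Si](CC)(CC)CC)CCC=C | intermediate
15 | methyl (E)-2-methyl-4-{4-methyl-2-[(S)-2-methyl-2-(triethylsilyloxy)hex-5-enyl]furan-3-yl}but-2-enoate | COC(=O)/C(C)=C/Cc1c(C)coc1C[C@@](C)(O[Si](CC)(CC)CC)CCC=C | intermediate
16 | terminal 1,2-diol of 15 (epimers at the secondary carbinol) | COC(=O)/C(C)=C/Cc1c(C)coc1C[C@@](C)(O[Si](CC)(CC)CC)CCC(O)CO | intermediate
17 | methyl (E)-2-methyl-4-{4-methyl-2-[(S)-2-methyl-5-oxo-2-(triethylsilyloxy)pentyl]furan-3-yl}but-2-enoate | COC(=O)/C(C)=C/Cc1c(C)coc1C[C@@](C)(O[Si](CC)(CC)CC)CCC=O | intermediate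
18 | (R)-4-benzyl-3-propanoyl-1,3-oxazolidin-2-one | CCC(=O)N1[C@H](Cc2ccccc2)COC1=O | starting material
19 | dibutylboron (Z)-enolate of 18 | C/C=C(\OB(CCCC)CCCC)N1[C@H](Cc2ccccc2)COC1=O | intermediate
20 | syn-aldol imide (C1 R, C2 S hydroxyl, C5 S; (R)-benzyloxazolidinone on C14; C12 methyl ester) | COC(=O)/C(C)=C/Cc1c(C)coc1C[C@@](C)(O[Si](CC)(CC)CC)CC[C@H](O)[C@@H](C)C(=O)N1[C@H](Cc2ccccc2)COC1=O | intermediate
21 | C2 triethylsilyl ether of imide 20 | COC(=O)/C(C)=C/Cc1c(C)coc1C[C@@](C)(O[Si](CC)(CC)CC)CC[C@H](O[Si](CC)(CC)CC)[C@@H](C)C(=O)N1[C@H](Cc2ccccc2)COC1=O | intermediate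
22 | C14 peroxy acid | COC(=O)/C(C)=C/Cc1c(C)coc1C[C@@](C)(O[Si](CC)(CC)CC)CC[C@H](O[Si](CC)(CC)CC)[C@@H](C)C(=O)OO | intermediate
23 | C14 carboxylic acid with C12 methyl ester (C1 R, C2 S, C5 S) | COC(=O)/C(C)=C/Cc1c(C)coc1C[C@@](C)(O[Si](CC)(CC)CC)CC[C@H](O[Si](CC)(CC)CC)[C@@H](C)C(O)=O | intermediate
24 | seco acid (C14 carboxylic acid, C12 (E)-allylic alcohol) | OC/C(C)=C/Cc1c(C)coc1C[C@@](C)(O[Si](CC)(CC)CC)CC[C@H](O[Si](CC)(CC)CC)[C@@H](C)C(O)=O | intermediate
25 | mixed 2,4,6-trichlorobenzoic anhydride of 24 | OC/C(C)=C/Cc1c(C)coc1C[C@@](C)(O[Si](CC)(CC)CC)CC[C@H](O[Si](CC)(CC)CC)[C@@H](C)C(=O)OC(=O)c1c(Cl)cc(Cl)cc1Cl | intermediate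
26 | fourteen-membered furan lactone (10E; 1R,2S,5S; C2 and C5 triethylsilyl ethers) | O=C1OC/C(C)=C/Cc2c(C)coc2C[C@@](C)(O[Si](CC)(CC)CC)CC[C@H](O[Si](CC)(CC)CC)[C@H]1C | intermediate
27 | trimethylsilyl ketene acetal of 26 (C1=C14 Z, C2 anti to the ring oxygen) | C[Si](C)(C)O/C1=C(/C)[C@@H](O[Si](CC)(CC)CC)CC[C@](C)(O[Si](CC)(CC)CC)Cc2occ(C)c2C/C=C(\C)CO1 | intermediate
28 | trimethylsilyl ester of acid 29 | C[Si](C)(C)OC(=O)[C@@]1(C)[C@H](C(C)=C)Cc2c(C)coc2C[C@@](C)(O[Si](CC)(CC)CC)CC[C@@H]1O[Si](CC)(CC)CC | intermediate
29 | ten-membered furanocarbocyclic acid (1S,2S,5S,10S) | OC(=O)[C@@]1(C)[C@H](C(C)=C)Cc2c(C)coc2C[C@@](C)(O[Si](CC)(CC)CC)CC[C@@H]1O[Si](CC)(CC)CC | intermediate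
30 | C14 primary alcohol (1R,2S,5S,10S) | OC[C@@]1(C)[C@H](C(C)=C)Cc2c(C)coc2C[C@@](C)(O[Si](CC)(CC)CC)CC[C@@H]1O[Si](CC)(CC)CC | intermediate
31 | C14 aldehyde (1S,2S,5S,10S) | O=C[C@@]1(C)[C@H](C(C)=C)Cc2c(C)coc2C[C@@](C)(O[Si](CC)(CC)CC)CC[C@@H]1O[Si](CC)(CC)CC | intermediate
32 | (14S)-homoallylic alcohol (1R,2S,5S,10S,14S) | C=CC[C@H](O)[C@@]1(C)[C@H](C(C)=C)Cc2c(C)coc2C[C@@](C)(O[Si](CC)(CC)CC)CC[C@@H]1O[Si](CC)(CC)CC | intermediate
33 | C14 acetate of 32 | C=CC[C@H](OC(C)=O)[C@@]1(C)[C@H](C(C)=C)Cc2c(C)coc2C[C@@](C)(O[Si](CC)(CC)CC)CC[C@@H]1O[Si](CC)(CC)CC | intermediate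
34 | tricyclic furan with ring A closed (1R,2S,5S,10S,14S) | CC(=O)O[C@H]1CC=C(C)[C@@H]2Cc3c(C)coc3C[C@@](C)(O[Si](CC)(CC)CC)CC[C@H](O[Si](CC)(CC)CC)[C@@]12C | intermediate
35 | furan endoperoxide (O–O bridge between C7 and C19) | CC(=O)O[C@H]1CC=C(C)[C@@H]2CC3=C(C)C4OOC3(O4)C[C@@](C)(O[Si](CC)(CC)CC)CC[C@H](O[Si](CC)(CC)CC)[C@@]12C | intermediate
36 | γ-hydroxybutenolide (C7 hemiketal, C7 epimers) | CC(=O)O[C@H]1CC=C(C)[C@@H]2CC3=C(C)C(=O)OC3(O)C[C@@](C)(O[Si](CC)(CC)CC)CC[C@H](O[Si](CC)(CC)CC)[C@@]12C | intermediate
37 | C7 methanesulfonate of 36 | CC(=O)O[C@H]1CC=C(C)[C@@H]2CC3=C(C)C(=O)OC3(OS(C)(=O)=O)C[C@@](C)(O[Si](CC)(CC)CC)CC[C@H](O[Si](CC)(CC)CC)[C@@]12C | intermediate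
38 | C2,C5-bis(triethylsilyl) ether of deisovaleryl-40 (C6=C7 E) | CC(=O)O[C@H]1CC=C(C)[C@@H]2CC3=C(C)C(=O)O/C3=C/[C@@](C)(O[Si](CC)(CC)CC)CC[C@H](O[Si](CC)(CC)CC)[C@@]12C | intermediate
39 | C2,C5-diol, deisovaleryl-40 | CC(=O)O[C@H]1CC=C(C)[C@@H]2CC3=C(C)C(=O)O/C3=C/[C@@](C)(O)CC[C@H](O)[C@@]12C | intermediate
40 | CNP0208239.1 (1S,2S,5S,10S,14S; C6=C7 E) | CC(=O)O[C@H]1CC=C(C)[C@@H]2CC3=C(C)C(=O)O/C3=C/[C@@](C)(O)CC[C@H](OC(=O)CC(C)C)[C@@]12C | target

## Step count and least certain steps

Total step count: 23. Longest linear sequence: 21 steps (steps 1, 3–5 and 7–23, from 1 to 40); steps 2 and 6 are side branches.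

**Step 14 (key step).** Enolisation may go towards the ring-cis ketene acetal, because a fourteen-membered ring does not forbid it; the chair would then exchange methyl and carboxyl at C1. The rearrangement may also take a boat-like path, or the C2 silyloxy group may be lost by β-elimination before silylation.

**Step 21.** Once the enol lactone forms, the C5 silyloxy group is allylic and may ionise; the ring-trans alkene isomer may form, or the sulfonate may reclose without elimination. The fallback replaces dehydration by dehydrogenation and sets out from 36. NaBH4 reduces the hemiketal through its open keto acid form to butenolide F6 (C7–H). Et3SiOTf and Et3N give 2-silyloxyfuran F7, and PhSeCl selenylates C7 to give selenide F8. H2O2 then brings about oxidative syn-elimination, which can take a hydrogen only from C6, and returns to the route at 38.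

**Step 17.** Addition to the neopentyl aldehyde may be slow, and facial selectivity may be poor if reagent and substrate preferences are mismatched. The fallback sets C14 on the ring by reduction and sets out from 31. CH2=CHCH2MgBr gives homoallylic alcohol F2 as a C14 mixture, ring-closing metathesis as in step 19 gives ring A alcohols F3, and Dess–Martin oxidation gives ketone F4. LiBH(s-Bu)3 should attack equatorially, as bulky hydrides do on cyclohexanones flanked by a quaternary carbon with an axial methyl, to give the axial (14S)-alcohol F5. Acetylation as in step 18 returns to the route at 34.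

**Step 12.** The carboxylate may be partly reduced at C14, or the enoate may undergo conjugate reduction. The fallback reduces both carbonyl groups and re-oxidises one, and sets out from 21. Excess i-Bu2AlH at −78 °C reduces the enoate to the allylic alcohol and stops the imide at the chelated hemiaminal stage, giving hydroxy aldehyde F1 on work-up. Pinnick oxidation (NaClO2, NaH2PO4, 2-methylbut-2-ene), to which the allylic alcohol is inert, returns to the route at 24.

## Further compounds

F1 | step 12 | hydroxy aldehyde (C14 aldehyde, C12 allylic alcohol) | OC/C(C)=C/Cc1c(C)coc1C[C@@](C)(O[Si](CC)(CC)CC)CC[C@H](O[Si](CC)(CC)CC)[C@@H](C)C=O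
F2 | step 17 | homoallylic alcohol, C14 epimers | C=CCC(O)[C@@]1(C)[C@H](C(C)=C)Cc2c(C)coc2C[C@@](C)(O[Si](CC)(CC)CC)CC[C@@H]1O[Si](CC)(CC)CC
F3 | step 17 | ring A alcohols, C14 epimers | OC1CC=C(C)[C@@H]2Cc3c(C)coc3C[C@@](C)(O[Si](CC)(CC)CC)CC[C@H](O[Si](CC)(CC)CC)[C@@]12C
F4 | step 17 | ring A C14 ketone | O=C1CC=C(C)[C@@H]2Cc3c(C)coc3C[C@@](C)(O[Si](CC)(CC)CC)CC[C@H](O[Si](CC)(CC)CC)[C@@]12C
F5 | step 17 | (14S)-alcohol, deacetyl-34 | O[C@H]1CC=C(C)[C@@H]2Cc3c(C)coc3C[C@@](C)(O[Si](CC)(CC)CC)CC[C@H](O[Si](CC)(CC)CC)[C@@]12C
F6 | step 21 | butenolide with C7–H (C7 epimers) | CC(=O)O[C@H]1CC=C(C)[C@@H]2CC3=C(C)C(=O)OC3C[C@@](C)(O[Si](CC)(CC)CC)CC[C@H](O[Si](CC)(CC)CC)[C@@]12C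
F7 | step 21 | 2-(triethylsilyloxy)furan (silyloxy on C19) | CC(=O)O[C@H]1CC=C(C)[C@@H]2Cc3c(C)c(O[Si](CC)(CC)CC)oc3C[C@@](C)(O[Si](CC)(CC)CC)CC[C@H](O[Si](CC)(CC)CC)[C@@]12C
F8 | step 21 | C7 phenylselanyl butenolide | CC(=O)O[C@H]1CC=C(C)[C@@H]2CC3=C(C)C(=O)OC3([Se]c4ccccc4)C[C@@](C)(O[Si](CC)(CC)CC)CC[C@H](O[Si](CC)(CC)CC)[C@@]12C
A1 | alternative 1 | ring A aldol with C10, C1 and C2 set (C11 and C5 as dioxolanes) | O=C1CCC2(OCCO2)[C@H](C[Si](C)(C)c2ccccc2)[C@@]1(C)[C@@H](O)CCC1(C)OCCO1
A2 | alternative 1 | 7-methyl-1,4-dioxaspiro[4.5]dec-6-en-8-one | O=C1CCC2(OCCO2)C=C1C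
A3 | alternative 1 | 3-(2-methyl-1,3-dioxolan-2-yl)propanal | O=CCCC1(C)OCCO1
A4 | alternative 1 | [(dimethylphenylsilyl)methyl]magnesium chloride | C[Si](C)(C[Mg]Cl)c1ccccc1
A5 | alternative 2 | isoxazoline-bridged ten-membered carbocycle | CC(=O)O[C@H]1CC=C(C)[C@@H]2C/C(=C(\C)C(=O)OC)C3=NO[C@](C)(C3)CC[C@H](OC(=O)CC(C)C)[C@@]12C
A6 | alternative 2 | acyclic nitrile oxide on C7 with the C5=C6 alkene | CC(=O)O[C@H]1CC=C(C)[C@H](C/C(C#[N+][O-])=C(\C)C(=O)OC)[C@@]1(C)[C@@H](OC(=O)CC(C)C)CCC(C)=C
A7 | alternative 3 | C14 alcohol, C5 triethylsilyl ether of deacetyl-40 | O[C@H]1CC=C(C)[C@@H]2CC3=C(C)C(=O)O/C3=C/[C@@](C)(O[Si](CC)(CC)CC)CC[C@H](OC(=O)CC(C)C)[C@@]12C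
A8 | alternative 3 | C14 aldehyde with a but-3-en-2-yl group on C10 (C11 epimers) | O=C[C@@]1(C)[C@H](C(C)C=C)CC2=C(C)C(=O)O/C2=C/[C@@](C)(O[Si](CC)(CC)CC)CC[C@@H]1OC(=O)CC(C)C
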